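Ring A is a benzene with four contiguous substituents (acyl C1', OH C2', CH2 C3', ether O C4') and two adjacent CH carbons (C5', C6'). It is disconnected at C1'–C2' and C3'–C4': a 6-alkoxypyridazine-3-carboxylate supplies C4', C5', C6' and C1', and a methyl ynol ether, tethered through O1, C2 and C3 of the dihydrofuran, supplies C3' and C2'. Heating should effect an intramolecular inverse-demand [4+2] addition and loss of N2, closing ring A and the dihydrofuran in one operation. The precursor is a chiral-pool (3R)-homopropargylic pyridazinyl ether carrying a benzyl-protected tertiary carbinol; the chalcone is completed by Claisen–Schmidt condensation.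

Key step: step 8

Remark: in precursor 14 the only stereocentre is C3 of the hexynyl chain (C2 is the quaternary carbon carrying two methyl groups), so the ether is named and drawn as (3R).
Remark: methoxyacetylene is prepared and used as the isolated, amine-free alkyne, because amines would bind BF3 in step 6.
Remark: the ester is kept as the activating group for the cycloaddition and converted to the acetyl group afterwards, so the enone is closed on an unprotected 2'-hydroxyacetophenone.

Step 1
Reactants: 1 methyl (4R)-2,2-dimethyl-1,3-dioxolane-4-carboxylate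
Product: 3 2-[(4R)-2,2-dimethyl-1,3-dioxolan-4-yl]propan-2-ol, via methyl ketone 2 (not isolated)
Conditions: MeMgBr (2.5 equiv), THF, 0 °C to rt
Reagents that add atoms: methylmagnesium bromide, C[Mg]Br
Why: Double Grignard addition to the ester through ketone 2 is faster than enolisation of the α-alkoxy carbonyl compounds, so the stereocentre of 1 is carried over unchanged.

Step 2
Reactants: 3 2-[(4R)-2,2-dimethyl-1,3-dioxolan-4-yl]propan-2-ol
Product: 4 (4R)-4-[2-(benzyloxy)propan-2-yl]-2,2-dimethyl-1,3-dioxolane
Conditions: NaH, BnBr, Bu4NI (cat.), THF/DMF, 0 to 50 °C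
Reagents that add atoms: benzyl bromide, BrCc1ccccc1
Why: Williamson etherification of the tertiary sodium alkoxide, with iodide catalysis to offset hindrance, leaves the base-stable acetonide intact.

Step 3
Reactants: 4 (4R)-4-[2-(benzyloxy)propan-2-yl]-2,2-dimethyl-1,3-dioxolane
Product: 5 (2R)-3-(benzyloxy)-3-methylbutane-1,2-diol
Conditions: 80% aq. AcOH, 45 °C
Reagents that add atoms: none
Why: Acid-catalysed acetal hydrolysis removes the terminal acetonide, while the tertiary benzyl ether, whose cation would be destabilised by the adjacent oxygenated carbon, should survive the mild acid.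

Step 4
Reactants: 5 (2R)-3-(benzyloxy)-3-methylbutane-1,2-diol
Product: 7 (2R)-2-[2-(benzyloxy)propan-2-yl]oxirane, via primary monotosylate 6 (not isolated)
Conditions: NaH (2.5 equiv), N-tosylimidazole (1.05 equiv), THF, 0 °C to rt
Reagents that add atoms: none
Why: The unhindered primary alkoxide is sulfonylated selectively and the secondary alkoxide then closes the oxirane by intramolecular Williamson displacement (3-exo-tet) at CH2, so no bond at the stereocentre is broken and it stays R.

Step 5
Reactants: 8 chloroacetaldehyde dimethyl acetal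
Product: 10 methoxyacetylene (methoxyethyne), via sodium methoxyacetylide 9 (not isolated)
Conditions: NaNH2 (3.2 equiv), liq. NH3, −33 °C; then cold aq. NaCl; distilled into THF at −78 °C
Reagents that add atoms: none
Why: Sodium amide effects two successive β-eliminations (of methanol, then of HCl) and deprotonates the alkyne to 9, which water protonates; this dehydroelimination of a haloacetal is the standard entry to 1-alkoxyalkynes.

Step 6
Reactants: 7 (2R)-2-[2-(benzyloxy)propan-2-yl]oxirane; 10 methoxyacetylene
Product: 12 (3R)-2-(benzyloxy)-6-methoxy-2-methylhex-5-yn-3-ol, via lithium methoxyacetylide 11 (not isolated)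
Conditions: 10 (2 equiv), n-BuLi, THF, −78 °C; BF3·OEt2; then 7, −78 °C; Et3N/aq. NaHCO3 quench; Et3N-treated silica
Reagents that add atoms: none
Why: BF3-promoted epoxide opening by a lithium alkoxyacetylide, established for terminal epoxides, proceeds by SN2 attack at the unhindered CH2 and leaves the stereocentre untouched, and the basic quench protects the acid-labile ynol ether.

Step 7
Reactants: 12 (3R)-2-(benzyloxy)-6-methoxy-2-methylhex-5-yn-3-ol; 13 methyl 6-chloropyridazine-3-carboxylate
Product: 14 methyl 6-{[(3R)-2-(benzyloxy)-6-methoxy-2-methylhex-5-yn-3-yl]oxy}pyridazine-3-carboxylate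
Conditions: NaH (1.05 equiv), THF, 0 °C; then 13 (1.15 equiv), −20 °C to rt
Reagents that add atoms: none
Why: SNAr through a Meisenheimer adduct displaces the chloride para to the ester on the electron-poor diazine, the low temperature and excess of 13 favour this over ester exchange, and the C–O bond at the stereocentre is not broken.

Step 8
Reactants: 14 methyl 6-{[(3R)-2-(benzyloxy)-6-methoxy-2-methylhex-5-yn-3-yl]oxy}pyridazine-3-carboxylate
Product: 16 methyl (2R)-2-[2-(benzyloxy)propan-2-yl]-4-methoxy-2,3-dihydro-1-benzofuran-5-carboxylate, via diazabicyclooctatriene cycloadduct 15 (not isolated)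
Conditions: degassed PhCl (0.01 M), 2,6-lutidine (0.2 equiv), 110–130 °C, sealed, base-washed glassware
Reagents that add atoms: none
Why: Proposed new method: the ynol ether (HOMO raised by OMe) should add across C3 and C6 of the 1,2-diazine (LUMO lowered by CO2Me) in an asynchronous inverse-electron-demand [4+2] addition, its nucleophilic CH2-bearing carbon bonding to the alkoxy-bearing ring carbon para to the ester and its methoxy-bearing carbon to the ester-bearing carbon, after which adduct 15 loses N2 by retro-[4+2] to give the benzene irreversibly. The closest known reaction type is the thermal intramolecular Diels–Alder reaction of 3-(but-3-ynyloxy)pyridazines, which gives 2,3-dihydrobenzofurans with loss of N2; ynamines are known to add to electron-poor pyridazines intermolecularly, but an ynol ether has not been used as the dienophile. Ring A closes as the six-membered ring of the [4+2] (new bonds C3a–C7a and C4–C5) and is aromatised by the cycloreversion, and the dihydrofuran closes in the same event as the five-membered ring fused at C3a–C7a, its size fixed by the three-atom O–CH–CH2 tether. No stereocentre is formed in 16 (the bridgeheads of 15 vanish on aromatisation) and no bond at C2, set in 1, is broken. Regiochemistry is fixed by the tether, so the only selectivity needed is rate: cycloaddition must outrun decay of the ynol ether, which is secured by the methyl group (no β-hydrogen for retro-ene loss to a ketene and no [3,3] path such as a benzyl or allyl group would open), by high dilution and by a dry, slightly basic medium that suppresses acid-catalysed hydration.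

Step 9
Reactants: 16 methyl (2R)-2-[2-(benzyloxy)propan-2-yl]-4-methoxy-2,3-dihydro-1-benzofuran-5-carboxylate
Product: 18 1-{(2R)-2-[2-(benzyloxy)propan-2-yl]-4-methoxy-2,3-dihydro-1-benzofuran-5-yl}ethan-1-one, via Weinreb amide 17 (not isolated)
Conditions: Me(MeO)NH·HCl (1.5 equiv), i-PrMgCl (3 equiv), THF, −20 to 0 °C; then MeMgBr (3 equiv), 0 °C to rt
Reagents that add atoms: methylmagnesium bromide, C[Mg]Br
Why: Aminolysis of the ester by the magnesium amide gives 17, whose chelated tetrahedral adduct with MeMgBr cannot add a second methyl group and releases the ketone on work-up (Weinreb ketone synthesis).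

Step 10
Reactants: 18 1-{(2R)-2-[2-(benzyloxy)propan-2-yl]-4-methoxy-2,3-dihydro-1-benzofuran-5-yl}ethan-1-one
Product: 19 1-{(2R)-2-[2-(benzyloxy)propan-2-yl]-4-hydroxy-2,3-dihydro-1-benzofuran-5-yl}ethan-1-one
Conditions: MgI2 (2.5 equiv), Et2O/toluene, 60–70 °C
Reagents that add atoms: none
Why: Chelation-assisted ether cleavage, in which magnesium bridges the ketone oxygen and the ortho methoxy oxygen and iodide removes the methyl group by SN2, spares the unchelated benzyl ether and the dihydrofuran ether.

Step 11
Reactants: 19 1-{(2R)-2-[2-(benzyloxy)propan-2-yl]-4-hydroxy-2,3-dihydro-1-benzofuran-5-yl}ethan-1-one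
Product: 20 1-[(2R)-4-hydroxy-2-(2-hydroxypropan-2-yl)-2,3-dihydro-1-benzofuran-5-yl]ethan-1-one
Conditions: H2 (1 atm), Pd/C, EtOAc, rt
Reagents that add atoms: none
Why: Hydrogenolysis cleaves the benzyl C–O bond, while the hydrogen-bonded aryl ketone and the aryl alkyl ether are inert at one atmosphere and room temperature.

Step 12
Reactants: 21 4-hydroxybenzaldehyde; 22 3-chloro-3-methylbut-1-yne
Product: 23 4-[(2-methylbut-3-yn-2-yl)oxy]benzaldehyde
Conditions: K2CO3, KI (cat.), CuI (cat.), DMF, 60 °C
Reagents that add atoms: none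
Why: Copper-assisted propargylic substitution lets the phenoxide alkylate the tertiary chloride at oxygen, the established way to aryl 1,1-dimethylpropargyl ethers.

Step 13
Reactants: 23 4-[(2-methylbut-3-yn-2-yl)oxy]benzaldehyde
Product: 25 2,2-dimethyl-2H-chromene-6-carbaldehyde, via ortho-allenylphenol 24 (not isolated)
Conditions: PhNEt2, 190 °C
Reagents that add atoms: none
Why: Aromatic propargyl Claisen rearrangement gives 24, whose 1,5-hydrogen shift and oxa-6π electrocyclisation close the chromene, and the two ortho positions are equivalent, so only one regioisomer can form.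

Step 14
Reactants: 20 1-[(2R)-4-hydroxy-2-(2-hydroxypropan-2-yl)-2,3-dihydro-1-benzofuran-5-yl]ethan-1-one; 25 2,2-dimethyl-2H-chromene-6-carbaldehyde
Product: 26 (2E)-3-(2,2-dimethyl-2H-chromen-6-yl)-1-[(2R)-4-hydroxy-2-(2-hydroxypropan-2-yl)-2,3-dihydro-1-benzofuran-5-yl]prop-2-en-1-one
Conditions: KOH (50% aq., 10 equiv), EtOH, rt, N2; then AcOH to pH 6, 0 °C
Reagents that add atoms: none
Why: Claisen–Schmidt condensation, in which the ketone enolate adds to the non-enolisable aldehyde and E1cB dehydration gives the conjugated E-enone under thermodynamic control, keeps the 2'-phenoxide open-chain in strong base and cannot affect C2, which has no acidic hydrogen.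

Compound list
1 | methyl (4R)-2,2-dimethyl-1,3-dioxolane-4-carboxylate | COC(=O)[C@H]1COC(C)(C)O1 | starting material
2 | 1-[(4R)-2,2-dimethyl-1,3-dioxolan-4-yl]ethan-1-one | CC(=O)[C@H]1COC(C)(C)O1 | intermediate
3 | 2-[(4R)-2,2-dimethyl-1,3-dioxolan-4-yl]propan-2-ol | CC(C)(O)[C@H]1COC(C)(C)O1 | intermediate
4 | (4R)-4-[2-(benzyloxy)propan-2-yl]-2,2-dimethyl-1,3-dioxolane | CC(C)(OCc1ccccc1)[C@H]1COC(C)(C)O1 | intermediate
5 | (2R)-3-(benzyloxy)-3-methylbutane-1,2-diol | CC(C)(OCc1ccccc1)[C@H](O)CO | intermediate
6 | (2R)-3-(benzyloxy)-2-hydroxy-3-methylbutyl 4-methylbenzenesulfonate | CC(C)(OCc1ccccc1)[C@H](O)COS(=O)(=O)c1ccc(C)cc1 | intermediate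
7 | (2R)-2-[2-(benzyloxy)propan-2-yl]oxirane | CC(C)(OCc1ccccc1)[C@H]1CO1 | intermediate
8 | chloroacetaldehyde dimethyl acetal (2-chloro-1,1-dimethoxyethane) | COC(CCl)OC | starting material
9 | sodium methoxyacetylide | [Na]C#COC | intermediate
10 | methoxyacetylene (methoxyethyne) | COC#C | intermediate
11 | lithium methoxyacetylide | [Li]C#COC | intermediate
12 | (3R)-2-(benzyloxy)-6-methoxy-2-methylhex-5-yn-3-ol | COC#CC[C@H](C(C)(C)OCc1ccccc1)O | intermediate
13 | methyl 6-chloropyridazine-3-carboxylate | COC(=O)c1ccc(Cl)nn1 | starting material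
14 | methyl 6-{[(3R)-2-(benzyloxy)-6-methoxy-2-methylhex-5-yn-3-yl]oxy}pyridazine-3-carboxylate | COC#CC[C@H](C(C)(C)OCc1ccccc1)Oc1ccc(C(=O)OC)nn1 | intermediate
15 | [4+2] adduct of 14: 2,3-diazabicyclo[2.2.2]octa-2,5,7-triene with CO2Me on bridgehead C1, OMe on alkene carbon C7, and an O–CH[C(CH3)2OBn]–CH2 bridge from bridgehead C4 (O) to alkene carbon C8 (CH2); side-chain centre R, bridgehead configuration left open because both diastereomers give 16 | COC(=O)C12C=CC3(N=N1)O[C@@H](C(C)(C)OCc1ccccc1)CC3=C2OC | intermediate
16 | methyl (2R)-2-[2-(benzyloxy)propan-2-yl]-4-methoxy-2,3-dihydro-1-benzofuran-5-carboxylate | COC(=O)c1ccc2c(c1OC)C[C@H](C(C)(C)OCc1ccccc1)O2 | intermediate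
17 | (2R)-2-[2-(benzyloxy)propan-2-yl]-N,4-dimethoxy-N-methyl-2,3-dihydro-1-benzofuran-5-carboxamide | CON(C)C(=O)c1ccc2c(c1OC)C[C@H](C(C)(C)OCc1ccccc1)O2 | intermediate
18 | 1-{(2R)-2-[2-(benzyloxy)propan-2-yl]-4-methoxy-2,3-dihydro-1-benzofuran-5-yl}ethan-1-one | CC(=O)c1ccc2c(c1OC)C[C@H](C(C)(C)OCc1ccccc1)O2 | intermediate
19 | 1-{(2R)-2-[2-(benzyloxy)propan-2-yl]-4-hydroxy-2,3-dihydro-1-benzofuran-5-yl}ethan-1-one | CC(=O)c1ccc2c(c1O)C[C@H](C(C)(C)OCc1ccccc1)O2 | intermediate
20 | 1-[(2R)-4-hydroxy-2-(2-hydroxypropan-2-yl)-2,3-dihydro-1-benzofuran-5-yl]ethan-1-one | CC(=O)c1ccc2c(c1O)C[C@H](C(C)(C)O)O2 | intermediate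
21 | 4-hydroxybenzaldehyde | O=Cc1ccc(O)cc1 | starting material
22 | 3-chloro-3-methylbut-1-yne | CC(C)(Cl)C#C | starting material
23 | 4-[(2-methylbut-3-yn-2-yl)oxy]benzaldehyde | CC(C)(C#C)Oc1ccc(C=O)cc1 | intermediate
24 | 4-hydroxy-3-(3-methylbuta-1,2-dien-1-yl)benzaldehyde | CC(C)=C=Cc1cc(C=O)ccc1O | intermediate
25 | 2,2-dimethyl-2H-chromene-6-carbaldehyde | CC1(C)C=Cc2cc(C=O)ccc2O1 | intermediate
26 | (2E)-3-(2,2-dimethyl-2H-chromen-6-yl)-1-[(2R)-4-hydroxy-2-(2-hydroxypropan-2-yl)-2,3-dihydro-1-benzofuran-5-yl]prop-2-en-1-one | CC1(C)C=Cc2cc(/C=C/C(=O)c3ccc4c(c3O)C[C@H](C(C)(C)O)O4)ccc2O1 | target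

Total step count: 14.
Longest linear sequence: 11 steps (steps 1, 2, 3, 4, 6, 7, 8, 9, 10, 11, 14, from 1 to 26).

Steps most likely to fail

Step 8. The risk is that the ynol ether decays (hydration by traces of acid or water, oligomerisation on prolonged heating) faster than it adds to the diazine, or that a stepwise zwitterionic addition stalls before the second bond forms. The fallback uses only known reactions, sets out from epoxide 7 and returns at 19. Commercial 1-fluoro-3-(methoxymethoxy)benzene is lithiated between its two substituents (n-BuLi, THF, −78 °C) and opens 7 at CH2 in the presence of BF3·OEt2 to give (2R)-3-(benzyloxy)-1-[2-fluoro-6-(methoxymethoxy)phenyl]-3-methylbutan-2-ol F1. Treatment with t-BuOK in DMSO closes the dihydrofuran by intramolecular SNAr on the aryl fluoride; the C–O bond at the carbinol carbon is not broken, so the configuration is kept, giving (2R)-2-[2-(benzyloxy)propan-2-yl]-4-(methoxymethoxy)-2,3-dihydro-1-benzofuran F2. Ortho-lithiation directed by the methoxymethoxy group (s-BuLi, TMEDA, THF, −78 °C; C5 is its only free ortho position) and acylation by N-methoxy-N-methylacetamide give 1-{(2R)-2-[2-(benzyloxy)propan-2-yl]-4-(methoxymethoxy)-2,3-dihydro-1-benzofuran-5-yl}ethan-1-one F3. HCl in MeOH then removes the acetal and delivers 19.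

Step 7. The risk is attack of the hindered alkoxide at the ester carbonyl (ester exchange), which releases methoxide that then consumes 13 in competition with substitution at C6. The fallback sets out from 12 and returns at 14. The sodium alkoxide of 12 (NaH, DMF) is reacted with 6-chloropyridazine-3-carboxylic acid as its sodium salt at 40–60 °C; a carboxylate cannot undergo exchange and still directs substitution to C6. This gives sodium 6-{[(3R)-2-(benzyloxy)-6-methoxy-2-methylhex-5-yn-3-yl]oxy}pyridazine-3-carboxylate F4, which is O-methylated with MeI in the same basic medium, without acidic work-up, to give 14.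

Step 9. The risk is incomplete aminolysis of the hindered, electron-rich ester, so that residual ester takes up two methyl groups and ends as the tertiary alcohol. The fallback sets out from 16 and returns at 18. Saponification (LiOH, THF/MeOH/H2O) gives (2R)-2-[2-(benzyloxy)propan-2-yl]-4-methoxy-2,3-dihydro-1-benzofuran-5-carboxylic acid F5. Excess MeLi (THF, 0 °C) converts its lithium carboxylate into the stable dilithium gem-diolate, which releases ketone 18 only on aqueous quench.

Further compounds
F1 | step 8 | (2R)-3-(benzyloxy)-1-[2-fluoro-6-(methoxymethoxy)phenyl]-3-methylbutan-2-ol | COCOc1cccc(F)c1C[C@@H](O)C(C)(C)OCc1ccccc1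
F2 | step 8 | (2R)-2-[2-(benzyloxy)propan-2-yl]-4-(methoxymethoxy)-2,3-dihydro-1-benzofuran | COCOc1cccc2c1C[C@H](C(C)(C)OCc1ccccc1)O2
F3 | step 8 | 1-{(2R)-2-[2-(benzyloxy)propan-2-yl]-4-(methoxymethoxy)-2,3-dihydro-1-benzofuran-5-yl}ethan-1-one | COCOc1c(C(C)=O)ccc2c1C[C@H](C(C)(C)OCc1ccccc1)O2
F4 | step 7 | sodium 6-{[(3R)-2-(benzyloxy)-6-methoxy-2-methylhex-5-yn-3-yl]oxy}pyridazine-3-carboxylate | COC#CC[C@H](C(C)(C)OCc1ccccc1)Oc1ccc(C(=O)[O-])nn1.[Na+]
F5 | step 9 | (2R)-2-[2-(benzyloxy)propan-2-yl]-4-methoxy-2,3-dihydro-1-benzofuran-5-carboxylic acid | COc1c(C(=O)O)ccc2c1C[C@H](C(C)(C)OCc1ccccc1)O2
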